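**Retrosynthetic overview**
- The last operation replaces a bromine placeholder on the pendant ring by hydrogen. The placeholder sits ortho to C1′ and para to the meta-methoxy group.
- Ring B is cut at C4–C4a and at C1–C8a. This frees ring A as plain veratrole and leaves the chain C1–C4 with its aryl group as a 5-aryl-3,4-dimethyloxolan-2-ol. In the forward direction one acid-catalysed operation exchanges the ring oxygen of the oxolane for an ortho-phenylene unit.
- Enabling feature: C4a and C8a of ring A are adjacent and lie para to the C7 and C6 methoxy groups, so they are the two most nucleophilic positions of C2v-symmetric veratrole. C1 is a para-methoxybenzylic carbon that ionises easily. The C3=C4 styrene bond is the dehydrated form of an aldehyde adduct at C4.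
- The lactol comes from an anti homoallylic alcohol by directed branched hydroformylation, in which CO supplies C4. The alcohol comes from 6-bromoveratraldehyde by asymmetric crotylboration, which sets C2, the only stereocentre that has to be carried.
- Ring order: the temporary oxolane forms in step 2 and opens again as ring B closes in step 3. Ring A and the pendant ring are bought.

Key step: step 3

Remark on numbering: the dihydronaphthalene numbering of the target is used for the chain carbons of all precursors (C1 aryl-bearing CH, C2 CH(CH3), C3 C(CH3), C4 =CH, then C4a to C8a; pendant ring C1′ to C6′).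

Assumption: (R)-TRIP is taken to direct the crotyl group to the Re face of the ortho-bromo aldehyde, as with other aryl aldehydes; should the sense be opposite, the equally available (S)-catalyst would be used.

**Step 1**
Reactants: 1 2-bromo-4,5-dimethoxybenzaldehyde; 2 (E)-crotylboronic acid pinacol ester
Product: 4 (1R,2R)-1-(2-bromo-4,5-dimethoxyphenyl)-2-methylbut-3-en-1-ol, via O-boryl ether 3 (not isolated)
Conditions: (R)-TRIP [(R)-3,3′-bis(2,4,6-triisopropylphenyl)-1,1′-binaphthyl-2,2′-diyl hydrogen phosphate] (5 mol %), 4 Å MS, PhMe, −30 °C; aq. NaHCO3 work-up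
Reagents that add atoms: none
Why: Chiral-phosphoric-acid-catalysed asymmetric crotylboration, in which the closed chair (Zimmerman–Traxler) transition state translates the E geometry of 2 into the anti relationship, and the catalyst, hydrogen-bonded to the pseudo-axial boronate oxygen and to the formyl hydrogen, should expose the Re face of 1, setting C1 as R and, decisive for the route, C2 as R.

**Step 2**
Reactants: 4 (1R,2R)-1-(2-bromo-4,5-dimethoxyphenyl)-2-methylbut-3-en-1-ol
Product: 6 (4R,5R)-5-(2-bromo-4,5-dimethoxyphenyl)-3,4-dimethyloxolan-2-ol (C2/C3 epimer mixture), via open-chain hydroxy aldehyde 5 (not isolated)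
Conditions: Rh(acac)(CO)2 (2 mol %), Ph2POMe (10 mol %), CO/H2 (1:1, 40 bar), 4 Å MS, THF, 40 °C
Reagents that add atoms: carbon monoxide, [C-]#[O+]
Why: Directed branched-selective rhodium-catalysed hydroformylation of a homoallylic alcohol, in which Ph2POMe exchanges reversibly with the carbinol OH and the bound phosphinite delivers the rhodium hydride through a chelate, so that the formyl group ends on the internal alkene carbon (C3) and 5 closes spontaneously to lactol 6; the new centres at C3 and C4 are not controlled and need not be, since step 3 erases both.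

**Step 3**
Reactants: 6 (4R,5R)-5-(2-bromo-4,5-dimethoxyphenyl)-3,4-dimethyloxolan-2-ol; 7 veratrole (1,2-dimethoxybenzene)
Product: 10 (1S,2S)-1-(2-bromo-4,5-dimethoxyphenyl)-6,7-dimethoxy-2,3-dimethyl-1,2-dihydronaphthalene, via 2,5-diaryloxolane 8 (not isolated), via 4-aryltetralin-1-ol 9 (not isolated)
Conditions: 7 (1.2 equiv), TfOH (10 mol %), CH2Cl2/HFIP (1,1,1,3,3,3-hexafluoropropan-2-ol) 4:1, 0.02 M, −40 °C to rt
Reagents that add atoms: none
Why: Acid ionises the hemiacetal of 6 first and veratrole captures the oxocarbenium ion para to a methoxy group (Friedel–Crafts hydroxyalkylation, bond C4–C4a) to give 8; on warming the C1–O bond of 8 ionises to the para-methoxy-stabilised benzylic cation, the newly attached ring attacks it through its free position para to the second methoxy group (bond C1–C8a) to give 9, and E1 loss of water from the benzylic C4–OH of 9 installs the C3=C4 styrene. The closest known reaction types are the acid-promoted Friedel–Crafts arylation of 2-oxy-oxolanes by veratrole, the acid-induced isomerisation of 2,5-diaryl-3,4-dimethyloxolanes to 1-aryl-1,2-dihydronaphthalenes and the one-pot annulation of arenes by gamma-aryl-gamma-butyrolactones to 4-aryltetralones, run here as one cascade. Ring B, the only ring closed, forms by 6-exo-trig attack of the arene on cationic C1 (the quinoid C1=C1′ bond lies outside the new ring), while the temporary oxolane ring is opened. The one new stereocentre, C1, is controlled by the C2 methyl centre: in the cation the C2–H bond eclipses the aryl plane to minimise A1,3 strain, so the tethered ring bonds on the face anti to the methyl group through a half-chair with both substituents pseudo-equatorial and should give the trans isomer, whereas the configurations at C1, C3 and C4 of 6, 8 and 9 are erased. Three selectivities are needed: site selectivity on veratrole, secured by its symmetry and by two adjacent positions that each lie para to a methoxy group; the choice of the ring that closes, secured by the bromine atom at C2′, which occupies the only pendant-ring position that is para to a methoxy group and within reach of a C4 cation, so that C2 and not the uncontrolled C3 survives as the stereocentre; and the order of ionisation, secured by the faster ionisation of a hemiacetal than of a benzylic ether at low temperature. Ionisation of 8 at C4 is harmless, because that cation can only re-close or lose the C3 proton to a styrene that converges on 10 after ionisation at C1.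

**Step 4**
Reactants: 10 (1S,2S)-1-(2-bromo-4,5-dimethoxyphenyl)-6,7-dimethoxy-2,3-dimethyl-1,2-dihydronaphthalene
Product: 12 (1R,2S)-1-(3,4-dimethoxyphenyl)-6,7-dimethoxy-2,3-dimethyl-1,2-dihydronaphthalene (target), via aryllithium 11 (not isolated)
Conditions: n-BuLi (1.1 equiv), THF, −78 °C, 10 min; then MeOH
Reagents that add atoms: none
Why: Bromine–lithium exchange followed by protonation, the exchange at −78 °C being much faster than deprotonation at C1 or addition to the trisubstituted styrene, so that the placeholder is replaced by hydrogen without touching C1, C2 or C3=C4 (the C1 descriptor changes from S to R only because bromine no longer raises the CIP rank of the pendant ring).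

**Compound list**
1 | 2-bromo-4,5-dimethoxybenzaldehyde | COc1cc(Br)c(C=O)cc1OC | starting material
2 | (E)-crotylboronic acid pinacol ester | C/C=C/CB1OC(C)(C)C(C)(C)O1 | starting material
3 | 2-{[(1R,2R)-1-(2-bromo-4,5-dimethoxyphenyl)-2-methylbut-3-en-1-yl]oxy}-4,4,5,5-tetramethyl-1,3,2-dioxaborolane | C=C[C@@H](C)[C@@H](OB1OC(C)(C)C(C)(C)O1)c1cc(OC)c(OC)cc1Br | intermediate
4 | (1R,2R)-1-(2-bromo-4,5-dimethoxyphenyl)-2-methylbut-3-en-1-ol | C=C[C@@H](C)[C@@H](O)c1cc(OC)c(OC)cc1Br | intermediate
5 | (3R,4R)-4-(2-bromo-4,5-dimethoxyphenyl)-4-hydroxy-2,3-dimethylbutanal (C2 epimer mixture) | O=CC(C)[C@@H](C)[C@@H](O)c1cc(OC)c(OC)cc1Br | intermediate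
6 | (4R,5R)-5-(2-bromo-4,5-dimethoxyphenyl)-3,4-dimethyloxolan-2-ol (C2/C3 epimer mixture) | OC1O[C@@H](c2cc(OC)c(OC)cc2Br)[C@H](C)C1C | intermediate
7 | veratrole (1,2-dimethoxybenzene) | COc1ccccc1OC | starting material
8 | (2R,3R)-2-(2-bromo-4,5-dimethoxyphenyl)-5-(3,4-dimethoxyphenyl)-3,4-dimethyloxolane (C4/C5 epimer mixture) | COc1ccc(C2O[C@@H](c3cc(OC)c(OC)cc3Br)[C@H](C)C2C)cc1OC | intermediate
9 | (3S,4S)-4-(2-bromo-4,5-dimethoxyphenyl)-6,7-dimethoxy-2,3-dimethyl-1,2,3,4-tetrahydronaphthalen-1-ol (C1/C2 epimer mixture) | COc1cc(Br)c([C@@H]2c3cc(OC)c(OC)cc3C(O)C(C)[C@H]2C)cc1OC | intermediate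
10 | (1S,2S)-1-(2-bromo-4,5-dimethoxyphenyl)-6,7-dimethoxy-2,3-dimethyl-1,2-dihydronaphthalene | COc1cc(Br)c([C@@H]2c3cc(OC)c(OC)cc3C=C(C)[C@H]2C)cc1OC | intermediate
11 | 2-[(1R,2S)-6,7-dimethoxy-2,3-dimethyl-1,2-dihydronaphthalen-1-yl]-4,5-dimethoxyphenyllithium | COc1cc([Li])c([C@@H]2c3cc(OC)c(OC)cc3C=C(C)[C@H]2C)cc1OC | intermediate
12 | (1R,2S)-1-(3,4-dimethoxyphenyl)-6,7-dimethoxy-2,3-dimethyl-1,2-dihydronaphthalene | COc1ccc([C@@H]2c3cc(OC)c(OC)cc3C=C(C)[C@H]2C)cc1OC | target

Total step count: 4. Longest linear sequence: 4 steps (1 to 4 to 6 to 10 to 12).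

**Steps most likely to fail**

1. Step 3.
   - What may go wrong: a second molecule of veratrole may capture the C4 benzylic cation before ring closure. C1 may ionise early, with intermolecular attack and poor facial control. The C2 configuration may erode by reversible proton loss from the C1 cation. Acid may transfer bromine or oligomerise the electron-rich styrene.
   - Fallback, from 6 back to 10: the first bond is made by organometallic addition instead of aromatic substitution. Lactol 6 is treated with 3,4-dimethoxyphenylmagnesium bromide (2.5 equiv, THF, 0 °C), which adds to the open aldehyde form and should give (1R,2R)-1-(2-bromo-4,5-dimethoxyphenyl)-4-(3,4-dimethoxyphenyl)-2,3-dimethylbutane-1,4-diol F1. This diol is then closed in a separate, purely intramolecular Friedel–Crafts cyclodehydration (TFA, CH2Cl2, 0 °C, no external arene) through 8 and 9 to 10.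

2. Step 2.
   - What may go wrong: branched-to-linear regiocontrol may be poor at an alkene that carries an allylic branch. Rhodium-hydride-induced alkene migration would erase C2.
   - Fallback, from 1 back to 6: C4 is brought in with the allyl reagent instead of with CO. Commercial (E)-2-methylbut-2-en-1-ol is borylated with B2pin2 ([Pd(MeCN)4](BF4)2 cat., DMSO/MeOH) to (E)-2-methylbut-2-en-1-ylboronic acid pinacol ester F2. Addition of F2 to 1 under the catalysis of step 1 should give (1R,2R)-1-(2-bromo-4,5-dimethoxyphenyl)-2,3-dimethylbut-3-en-1-ol F3.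
   - Hydroboration and oxidation (9-BBN, THF; NaOH, H2O2) then gives (1R,2R)-1-(2-bromo-4,5-dimethoxyphenyl)-2,3-dimethylbutane-1,4-diol F4. Oxidative lactonisation (TEMPO, PhI(OAc)2, CH2Cl2) gives (4R,5R)-5-(2-bromo-4,5-dimethoxyphenyl)-3,4-dimethyloxolan-2-one F5. Reduction with i-Bu2AlH (CH2Cl2, −78 °C) returns lactol 6.

3. Step 1.
   - What may go wrong: facial selectivity and rate may both be insufficient with an ortho-substituted, electron-rich aldehyde.
   - Fallback, from 1 back to 4: the configuration is taken from the chiral pool by chirality transfer. Commercial (S)-but-3-yn-2-ol is converted (MsCl, Et3N, CH2Cl2, 0 °C) into (S)-but-3-yn-2-yl methanesulfonate F6. Treatment with Pd(OAc)2/PPh3 (cat.) and Et2Zn in THF at −20 °C in the presence of 1 proceeds by anti SN2′ addition of zerovalent palladium, transmetalation to zinc and cyclic SE2′ addition. The result is net inversion at the propargylic carbon with anti selectivity, which should give (1R,2R)-1-(2-bromo-4,5-dimethoxyphenyl)-2-methylbut-3-yn-1-ol F7. Semihydrogenation (H2, Pd/CaCO3 poisoned with Pb(OAc)2, quinoline, EtOAc) returns 4.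

**Further compounds**
F1 | step 3 | (1R,2R)-1-(2-bromo-4,5-dimethoxyphenyl)-4-(3,4-dimethoxyphenyl)-2,3-dimethylbutane-1,4-diol (C3/C4 epimer mixture) | COc1ccc(C(O)C(C)[C@@H](C)[C@@H](O)c2cc(OC)c(OC)cc2Br)cc1OC
F2 | step 2 | (E)-2-methylbut-2-en-1-ylboronic acid pinacol ester | C/C=C(\C)CB1OC(C)(C)C(C)(C)O1
F3 | step 2 | (1R,2R)-1-(2-bromo-4,5-dimethoxyphenyl)-2,3-dimethylbut-3-en-1-ol | C=C(C)[C@@H](C)[C@@H](O)c1cc(OC)c(OC)cc1Br
F4 | step 2 | (1R,2R)-1-(2-bromo-4,5-dimethoxyphenyl)-2,3-dimethylbutane-1,4-diol (C3 epimer mixture) | OCC(C)[C@@H](C)[C@@H](O)c1cc(OC)c(OC)cc1Br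
F5 | step 2 | (4R,5R)-5-(2-bromo-4,5-dimethoxyphenyl)-3,4-dimethyloxolan-2-one (C3 epimer mixture) | O=C1O[C@@H](c2cc(OC)c(OC)cc2Br)[C@H](C)C1C
F6 | step 1 | (S)-but-3-yn-2-yl methanesulfonate | C#C[C@H](C)OS(C)(=O)=O
F7 | step 1 | (1R,2R)-1-(2-bromo-4,5-dimethoxyphenyl)-2-methylbut-3-yn-1-ol | C#C[C@@H](C)[C@@H](O)c1cc(OC)c(OC)cc1Br
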